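A reading at 3.0 h cannot be looked up, since the earlier runs stop at 90.0 min, so a quick number needs another clock.

in all of them: substrate 0.050 M
- epsilon: enzyme 0.06 mol%; run made earlier
- eta: enzyme 0.087 mol%; run made earlier
- delta: enzyme 0.14 mol%; run made earlier
- noon: enzyme 0.12 mol%; time 3.0 h
- dusk: enzyme 0.059 mol%; time 3.0 h

| run | time / min | product / % | substrate / % | complex / % |
|---|---|---|---|---|
| epsilon | 8.00 | 6.5 | 93.3 | 1.2 |
| epsilon | 25.0 | 15.5 | 84.0 | 0 |
| epsilon | 40.0 | 19.3 | 78.3 | 1.6 |
| epsilon | 60.0 | 24.7 | 74.7 | 0 |
| epsilon | 90.0 | 30.1 | 70.2 | 0.6 |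
| eta | 8.00 | 7.7 | 91.1 | 1.0 |
| eta | 25.0 | 19.1 | 81.3 | 0 |
| eta | 40.0 | 24.1 | 73.2 | 0.1 |
| eta | 60.0 | 29.1 | 72.4 | 0 |
| eta | 90.0 | 33.2 | 66.8 | 0 |
| delta | 8.00 | 11.3 | 88.2 | 0 |
| delta | 25.0 | 26.7 | 74.5 | 0.4 |
| delta | 40.0 | 29.5 | 69.6 | 0.6 |
| delta | 60.0 | 36.9 | 63.1 | 0 |
| delta | 90.0 | 40.1 | 61.4 | 0 |

(scatter of a reading: 1 percentage point)

* which of these there is most of at the end, counted by the substrate in it, noon (substrate / product / complex)
* which of these there is most of at the end, counted by the substrate in it, dusk (substrate / product / complex)
* amount of the one of these that there is most of at the end, in percent of the substrate charged, noon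
* amount of the one of these that there is most of at the end, in percent of the substrate charged, dusk



Your hunch has noon's larger loading putting product ahead of substrate. To test it, divide each rate by the loading c, so that the loading drops out and time stays, rescaled, and count each flask in delta's minutes:

τ = t × c / c(delta)

τ(dusk) = 3.0 h × 0.059 mol% / 0.14 mol% = 75.9 min

τ(noon) = 3.0 h × 0.12 mol% / 0.14 mol% = 154 min

τ, the delta-equivalent time (a normalised time), is the time delta takes to build up the same loading × time. The check comes from the epsilon run: its last reading has τ = 38.6 min, and there substrate reads 70.2%, against 69.6% for delta at 40.0 min, with a scatter of 1 percentage point.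

So dusk falls near the middle of delta's last two readings, and my reckoning gives substrate about 62.3%. Noon lies beyond delta, so my reckoning places it below 61.4%. But substrate lost 1.7 points between those readings and still leads product, 61.4% against 40.1%, so I expect substrate to stay ahead of product at noon.

The forecast agrees on substrate in both flasks: 55% (51.5% to 58%) for noon and 61.5% (59% to 64%) for dusk, on the ground that “time and loading are interchangeable”.

The flasks give substrate 56.7% at noon and 62.2% at dusk, both inside those ranges.

    2 complex → spent catalyst (k = 1.30 × 10⁵ L mol⁻¹ h⁻¹)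
    complex ⇌ enzyme + product (K = 0.0540 M, k = 2000 h⁻¹)
    substrate + enzyme ⇌ complex (K = 17.0 L mol⁻¹, k = 2.60 × 10⁶ L mol⁻¹ h⁻¹)

Noon at 1.50 h has τ = 77.1 min, beside 75.9 min for dusk at its end. The difference in loading of enzyme is the main reason for the gap between the two flasks at the end: noon's substrate stands at 56.7%, and at 62.2% without that difference. At these nearly equal values of τ the two flasks stand alike: noon at 1.50 h holds substrate 62.0% and spent catalyst 77.1% of the catalyst charged, dusk at 3.00 h substrate 62.2% and spent catalyst 76.9%.

The runs come from a simulation for substances that don't exist, noise included.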